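**Retrosynthetic overview**

1. Endgame: the two B-ring phenols are released from aryl tosylates with hydroxide. The prenyl group is put on C6 by an α-selective Suzuki coupling of a C6 bromide, so that no prenyl alkene is present in the carbene step.
2. Key disconnection: the pyran ring (O1–C2–C3–C4–C4a–C8a) is taken back to a furan ring by excising C3 together with the B ring. The precursors are 5-bromo-4,6-dimethoxybenzofuran and an aryl(chloro)carbene from a chlorodiazirine; carbon insertion into C2=C3 gives the isoflavylium ion, and hydride at C2 gives the 2H-chromene.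
3. Enabling feature: the O1–C2=C3 enol-ether bond of the benzofuran is its only non-benzenoid π bond. The O1 lone pair and the 5,7-dimethoxy A ring make the chromenylium cation easy to reach and direct hydride to C2. C3 of the target is an sp2 carbon bearing only the aryl group, which is what an aryl carbyne equivalent delivers.
4. Fragments: the benzofuran comes from 3,5-dimethoxyphenol (bromination para to OH, O-alkylation, cyclodehydration; symmetry fixes the regiochemistry). The diazirine comes from 2,4-dihydroxybenzonitrile (tosylation, amidine, Graham oxidation); the tosylates make the aryl group electron-poor, so the diazirine is stable and the carbene electrophilic.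
5. Ring order: A and B rings are bought; furan ring (step 3); diazirine ring (step 6, lost as N2); transient cyclopropane and its expansion to the pyran ring (step 7).

Key step: step 7

Remark on the chemistry: the target has no stereocentre and no stereogenic double bond (C3=C4 is endocyclic, the prenyl terminus carries two methyl groups). It is achiral, so the route needs no stereocontrol.

**Route**

Step 1
Reactants: 1 3,5-dimethoxyphenol
Product: 2 4-bromo-3,5-dimethoxyphenol
Conditions: NBS (1.0 equiv), CH2Cl2, −78 → 0 °C
Reagents that add atoms: N-bromosuccinimide, O=C1CCC(=O)N1Br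
Why: Electrophilic aromatic bromination, in which the free hydroxyl should direct para to the carbon flanked by the two methoxy groups and activated by all three oxygens, while one equivalent of NBS at low temperature should hold the reaction at the monobromide.

Step 2
Reactants: 2 4-bromo-3,5-dimethoxyphenol; 3 bromoacetaldehyde diethyl acetal
Product: 4 2-(4-bromo-3,5-dimethoxyphenoxy)acetaldehyde diethyl acetal
Conditions: K2CO3, KI (cat.), DMF, 110 °C
Reagents that add atoms: none
Why: Williamson ether synthesis of the phenoxide with the primary bromide, under basic conditions to which the acetal and the aryl bromide are inert.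

Step 3
Reactants: 4 2-(4-bromo-3,5-dimethoxyphenoxy)acetaldehyde diethyl acetal
Product: 6 5-bromo-4,6-dimethoxybenzofuran, via 3-ethoxy-2,3-dihydrobenzofuran 5 (not isolated)
Conditions: Amberlyst-15, toluene, 90 °C, 4 Å MS, high dilution
Reagents that add atoms: none
Why: Acid-catalysed cyclodehydration of an aryloxyacetaldehyde acetal (intramolecular Friedel–Crafts attack of the oxocarbenium ion on the ring carbon ortho to the ether oxygen and ortho/para to the methoxy groups, then loss of ethanol from 5), in which the two ortho positions are equivalent by symmetry so that only one benzofuran can form.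

Step 4
Reactants: 7 2,4-dihydroxybenzonitrile
Product: 8 4-cyano-1,3-phenylene bis(4-methylbenzenesulfonate)
Conditions: TsCl (2.3 equiv), Et3N, DMAP (cat.), CH2Cl2, 0 °C → rt
Reagents that add atoms: 4-toluenesulfonyl chloride, Cc1ccc(cc1)S(Cl)(=O)=O
Why: Sulfonylation of both phenols, which turns the resorcinol donors into acceptors so that the later chlorodiazirine should be stable and its carbene electrophilic.

Step 5
Reactants: 8 4-cyano-1,3-phenylene bis(4-methylbenzenesulfonate)
Product: 10 2,4-bis(tosyloxy)benzamidinium chloride, via lithium bis(trimethylsilyl)amidinate 9 (not isolated)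
Conditions: LiHMDS (1.2 equiv), THF, 0 °C → rt; then HCl (4 M in dioxane), 0 °C, precipitation with Et2O
Reagents that add atoms: lithium hexamethyldisilazide, [Li]N([Si](C)(C)C)[Si](C)(C)C; hydrogen chloride, Cl
Why: Amidine synthesis by addition of the hindered silylamide to a non-enolizable aryl nitrile that is activated by two sulfonyloxy groups, followed by N-desilylation and salt formation with anhydrous HCl.

Step 6
Reactants: 10 2,4-bis(tosyloxy)benzamidinium chloride
Product: 11 3-chloro-3-[2,4-bis(tosyloxy)phenyl]-3H-diazirine
Conditions: NaOCl (aq), LiCl, DMSO, pentane, 0 °C → rt, dark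
Reagents that add atoms: sodium hypochlorite, [Na+].[O-]Cl
Why: Graham oxidation of an amidinium salt to the 3-chloro-3-aryl-3H-diazirine, which is reliable for aryl amidines without strongly donating groups and which the aryl tosylates should survive.

Step 7
Reactants: 6 5-bromo-4,6-dimethoxybenzofuran; 11 3-chloro-3-[2,4-bis(tosyloxy)phenyl]-3H-diazirine
Product: 15 4-(6-bromo-5,7-dimethoxy-2H-chromen-3-yl)-1,3-phenylene bis(4-methylbenzenesulfonate), via aryl(chloro)carbene 12 (not isolated), via chlorocyclopropane 13 (not isolated), via isoflavylium chloride 14 (not isolated)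
Conditions: 11 (2 equiv, in portions), MeCN, 60 °C, dark, Ar; then EtOH, NaBH4, −20 → 0 °C
Reagents that add atoms: none
Why: Proposed new method: thermal loss of N2 from 11 gives the singlet aryl(chloro)carbene 12, made electrophilic by its two sulfonyloxy groups, which should add in a [2+1] cycloaddition to the O1–C2=C3 enol-ether bond of 6, the only non-benzenoid and most nucleophilic π bond present (the prenyl alkene is deliberately still absent), to give cyclopropane 13. Ionization of the C–Cl bond with disrotatory 2π-electrocyclic opening of the old C2–C3 bond (cyclopropyl to allyl cation, pushed by the O1 lone pair and the dimethoxyaryl ring) then expands the five-membered furan ring to the six-membered aromatic chromenylium ring of 14, with the carbene carbon inserted as C3 and carrying the B ring; the pyran ring is thus made by cycloaddition and ring opening, not by a cyclization. The chloride epimer with chlorine anti to the five-membered ring cannot open in a concerted way but should equilibrate with the reactive epimer by reversible heterolysis of the bond between the carbene carbon and the benzylic ring carbon (trioxygenated benzylic cation and α-chlorobenzylic anion, a donor–acceptor cyclopropane). Sodium borohydride is then expected to deliver hydride to C2, the unhindered oxocarbenium carbon, whereas C4 is flanked by the 5-methoxy group and the ortho-substituted 3-aryl group and is deactivated by donation from the 5- and 7-methoxy groups, and the product is the conjugated stilbene-type 2H-chromene. The closest known reactions are the Ciamician–Dennstedt-type carbon insertion of aryl chlorodiazirines into indoles and pyrroles, the dihalocarbene (Parham) ring expansion of benzofurans to 2H-chromenes and the hydride reduction of benzopyrylium salts to 2H-chromenes. No stereocentre remains in 15, because the two cyclopropane stereocentres end as an sp2 carbon and a CH2 group.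

Step 8
Reactants: 15 4-(6-bromo-5,7-dimethoxy-2H-chromen-3-yl)-1,3-phenylene bis(4-methylbenzenesulfonate); 16 3-methylbut-2-enylboronic acid pinacol ester
Product: 17 4-[5,7-dimethoxy-6-(3-methylbut-2-enyl)-2H-chromen-3-yl]-1,3-phenylene bis(4-methylbenzenesulfonate)
Conditions: Pd(OAc)2 (cat.), bulky biarylphosphine ligand chosen for α-selective allyl transfer (cat.), K3PO4 (aq), THF, 40 °C
Reagents that add atoms: none
Why: Suzuki–Miyaura coupling of the aryl bromide with an allylboronate under ligand control for coupling at the boron-bearing carbon, which should give the linear prenyl arene while the aryl tosylates and the chromene double bond stay untouched at this temperature.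

Step 9
Reactants: 17 4-[5,7-dimethoxy-6-(3-methylbut-2-enyl)-2H-chromen-3-yl]-1,3-phenylene bis(4-methylbenzenesulfonate)
Product: 18 dehydroglyasperin D
Conditions: KOH (aq, 2 M), 1,4-dioxane, 70 °C, Ar; then AcOH to pH 6
Reagents that add atoms: none
Why: Hydrolytic cleavage of both aryl sulfonates by hydroxide attack at sulfur with phenoxide as leaving group, under non-acidic and methanol-free conditions that should avoid acid-triggered cyclization of the 2'-hydroxyl onto C4 and O-methylation of the phenoxides, and that leave the methyl ethers and both alkenes intact.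

**Compound list**

1 | 3,5-dimethoxyphenol | COc1cc(O)cc(OC)c1 | starting material
2 | 4-bromo-3,5-dimethoxyphenol | COc1cc(O)cc(OC)c1Br | intermediate
3 | bromoacetaldehyde diethyl acetal (2-bromo-1,1-diethoxyethane) | CCOC(CBr)OCC | starting material
4 | 2-(4-bromo-3,5-dimethoxyphenoxy)acetaldehyde diethyl acetal | CCOC(COc1cc(OC)c(Br)c(OC)c1)OCC | intermediate
5 | 5-bromo-3-ethoxy-4,6-dimethoxy-2,3-dihydrobenzofuran (racemic, not isolated) | CCOC1COc2cc(OC)c(Br)c(OC)c12 | intermediate
6 | 5-bromo-4,6-dimethoxybenzofuran | COc1cc2occc2c(OC)c1Br | intermediate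
7 | 2,4-dihydroxybenzonitrile | N#Cc1ccc(O)cc1O | starting material
8 | 4-cyano-1,3-phenylene bis(4-methylbenzenesulfonate) | N#Cc1ccc(OS(=O)(=O)c2ccc(C)cc2)cc1OS(=O)(=O)c1ccc(C)cc1 | intermediate
9 | lithium N,N'-bis(trimethylsilyl)-2,4-bis(tosyloxy)benzamidinate (not isolated) | [Li]N([Si](C)(C)C)C(=N[Si](C)(C)C)c1ccc(OS(=O)(=O)c2ccc(C)cc2)cc1OS(=O)(=O)c1ccc(C)cc1 | intermediate
10 | 2,4-bis(tosyloxy)benzamidinium chloride | NC(=N)c1ccc(OS(=O)(=O)c2ccc(C)cc2)cc1OS(=O)(=O)c1ccc(C)cc1.Cl | intermediate
11 | 3-chloro-3-[2,4-bis(tosyloxy)phenyl]-3H-diazirine | ClC1(N=N1)c1ccc(OS(=O)(=O)c2ccc(C)cc2)cc1OS(=O)(=O)c1ccc(C)cc1 | intermediate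
12 | [2,4-bis(tosyloxy)phenyl]chlorocarbene (not isolated) | Cl[C]c1ccc(OS(=O)(=O)c2ccc(C)cc2)cc1OS(=O)(=O)c1ccc(C)cc1 | intermediate
13 | 1-[2,4-bis(tosyloxy)phenyl]-5-bromo-1-chloro-4,6-dimethoxy-1a,6b-dihydro-1H-cyclopropa[b]benzofuran (cis-fused, racemic, both epimers at the chlorine-bearing carbon, not isolated) | COc1cc2OC3C(c2c(OC)c1Br)C3(Cl)c1ccc(OS(=O)(=O)c2ccc(C)cc2)cc1OS(=O)(=O)c1ccc(C)cc1 | intermediate
14 | 3-[2,4-bis(tosyloxy)phenyl]-6-bromo-5,7-dimethoxychromenylium chloride (not isolated) | COc1cc2[o+]cc(-c3ccc(OS(=O)(=O)c4ccc(C)cc4)cc3OS(=O)(=O)c3ccc(C)cc3)cc2c(OC)c1Br.[Cl-] | intermediate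
15 | 4-(6-bromo-5,7-dimethoxy-2H-chromen-3-yl)-1,3-phenylene bis(4-methylbenzenesulfonate) | COc1cc2OCC(c3ccc(OS(=O)(=O)c4ccc(C)cc4)cc3OS(=O)(=O)c3ccc(C)cc3)=Cc2c(OC)c1Br | intermediate
16 | 3-methylbut-2-enylboronic acid pinacol ester | CC(C)=CCB1OC(C)(C)C(C)(C)O1 | starting material
17 | 4-[5,7-dimethoxy-6-(3-methylbut-2-enyl)-2H-chromen-3-yl]-1,3-phenylene bis(4-methylbenzenesulfonate) | COc1cc2OCC(c3ccc(OS(=O)(=O)c4ccc(C)cc4)cc3OS(=O)(=O)c3ccc(C)cc3)=Cc2c(OC)c1CC=C(C)C | intermediate
18 | dehydroglyasperin D, 4-[5,7-dimethoxy-6-(3-methylbut-2-en-1-yl)-2H-chromen-3-yl]benzene-1,3-diol | COc1cc2c(c(OC)c1CC=C(C)C)C=C(c1ccc(O)cc1O)CO2 | target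

**Step count**

Total: 9 steps. Longest linear sequence: 6 steps (steps 1–3 or 4–6, then 7–9).

**Steps most likely to fail**

1. Step 7 (proposed new method). Several processes could defeat it:
   - The carbene may be consumed unproductively, by azine formation, by formal C–H insertion at the furan carbons through opening of the wrong cyclopropane bond, or by attack on the arene.
   - The cyclopropane epimer with chlorine anti to the ring may open incompletely.
   - Hydride may be delivered to C4 in competition with C2.

   Fallback, from 6 back to 15, by known reactions: the carbon atom is inserted with dibromocarbene and the B ring is attached afterwards.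
   - Dibromocarbene (CHBr3, 50% NaOH, BnEt3NCl, CH2Cl2, 0 °C) should add to the C2=C3 bond of 6 to give 1,1,5-tribromo-4,6-dimethoxy-1a,6b-dihydro-1H-cyclopropa[b]benzofuran F1, in which one bromine is always syn to the ring.
   - On warming in aqueous acetone with NaHCO3, F1 should open with loss of bromide and capture of water to the lactol 3,6-dibromo-5,7-dimethoxy-2H-chromen-2-ol F2 (Parham ring expansion).
   - NaBH4 in MeOH should reduce F2 through its open hydroxy-enal form to (E)-2-bromo-3-(3-bromo-6-hydroxy-2,4-dimethoxyphenyl)prop-2-en-1-ol F3 (CH2OH cis to the aryl group). This fixes C2 at the CH2 level without any regiochemical question.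
   - Mitsunobu etherification (PPh3, DIAD, THF) should close 3,6-dibromo-5,7-dimethoxy-2H-chromene F4.
   - The B ring comes from commercial 4-bromoresorcinol: tosylation (TsCl, Et3N) gives 4-bromo-1,3-phenylene bis(4-methylbenzenesulfonate) F5, and Miyaura borylation (B2pin2, Pd(dppf)Cl2, KOAc, dioxane, 80 °C) gives 4-(4,4,5,5-tetramethyl-1,3,2-dioxaborolan-2-yl)-1,3-phenylene bis(4-methylbenzenesulfonate) F6.
   - Suzuki–Miyaura coupling of F6 with F4 (Pd(PPh3)4, K2CO3, dioxane/water, 70 °C) should give 15; the alkenyl C–Br bond is expected to react before the hindered, electron-rich aryl C–Br bond.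

2. Step 3. Ipso-protonation of the very electron-rich ring may cause loss or migration of bromine, and the electron-rich benzofuran may oligomerize under acid.

   Fallback, from 2 back to 6, building the furan ring without hot acid:
   - Ortho-formylation of 2 (MgCl2, Et3N, paraformaldehyde, MeCN, reflux; both ortho positions are equivalent) should give 3-bromo-6-hydroxy-2,4-dimethoxybenzaldehyde F7.
   - Corey–Chaykovsky reaction with dimethylsulfoxonium methylide (Me3S(O)I, NaH, DMSO, rt), through epoxide formation and 5-exo opening by the phenoxide, should give 5-bromo-4,6-dimethoxy-2,3-dihydrobenzofuran-3-ol F8.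
   - Dehydration of this strongly activated benzylic alcohol (PPTS cat., CH2Cl2, rt) should give 6.

3. Step 8. Oxidative addition at the di-ortho-substituted bromide may be slow, the allylboronate may couple through its γ-carbon (reverse-prenyl isomer), and the boronate may protodeboronate.

   Fallback, from 15 back to 17, separating C–C coupling from construction of the trisubstituted alkene:
   - Stille coupling with allyltributylstannane (Pd(PPh3)4, toluene, 100 °C), in which α- and γ-attack give the same product, should give 4-(6-allyl-5,7-dimethoxy-2H-chromen-3-yl)-1,3-phenylene bis(4-methylbenzenesulfonate) F9.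
   - Olefin cross-metathesis of F9 with excess 2-methyl-2-butene (Grubbs second-generation catalyst, CH2Cl2, 40 °C) should give 17; the endocyclic trisubstituted chromene alkene is expected to stay inert.

**Further compounds**

F1 | step 7 | 1,1,5-tribromo-4,6-dimethoxy-1a,6b-dihydro-1H-cyclopropa[b]benzofuran | COc1cc2OC3C(c2c(OC)c1Br)C3(Br)Br
F2 | step 7 | 3,6-dibromo-5,7-dimethoxy-2H-chromen-2-ol | COc1cc2OC(O)C(Br)=Cc2c(OC)c1Br
F3 | step 7 | (E)-2-bromo-3-(3-bromo-6-hydroxy-2,4-dimethoxyphenyl)prop-2-en-1-ol | OC/C(Br)=C\c1c(O)cc(OC)c(Br)c1OC
F4 | step 7 | 3,6-dibromo-5,7-dimethoxy-2H-chromene | COc1cc2OCC(Br)=Cc2c(OC)c1Br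
F5 | step 7 | 4-bromo-1,3-phenylene bis(4-methylbenzenesulfonate) | Brc1ccc(OS(=O)(=O)c2ccc(C)cc2)cc1OS(=O)(=O)c1ccc(C)cc1
F6 | step 7 | 4-(4,4,5,5-tetramethyl-1,3,2-dioxaborolan-2-yl)-1,3-phenylene bis(4-methylbenzenesulfonate) | CC1(C)OB(OC1(C)C)c1ccc(OS(=O)(=O)c2ccc(C)cc2)cc1OS(=O)(=O)c1ccc(C)cc1
F7 | step 3 | 3-bromo-6-hydroxy-2,4-dimethoxybenzaldehyde | COc1cc(O)c(C=O)c(OC)c1Br
F8 | step 3 | 5-bromo-4,6-dimethoxy-2,3-dihydrobenzofuran-3-ol (racemic) | COc1cc2OCC(O)c2c(OC)c1Br
F9 | step 8 | 4-(6-allyl-5,7-dimethoxy-2H-chromen-3-yl)-1,3-phenylene bis(4-methylbenzenesulfonate) | COc1cc2OCC(c3ccc(OS(=O)(=O)c4ccc(C)cc4)cc3OS(=O)(=O)c3ccc(C)cc3)=Cc2c(OC)c1CC=C
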